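With a small charge of reagent, 11 mM in the red run, the target readings top out near 2.00 h, as they do with the 22 mM of the green run, and both runs leave starting material behind. So you work with what is left, not with what is made.

| flask | starting material | reagent | remark | time |
|---|---|---|---|---|
| green | 20 mM | 22 mM (fed, over 20 min) | the very flask that is asked about, followed so far |  |
| red | 20 mM | 11 mM (fed, over 20 min) | run made earlier |  |
| flask | 20 mM | 22.0 mM (fed, over 20 min) |  | 10 h |

| run | time / h | target / % | starting material / % |
|---|---|---|---|
| green | 0.500 | 22.7 | 69.8 |
| green | 0.667 | 27.0 | 60.9 |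
| green | 1.00 | 32.6 | 50.3 |
| green | 1.33 | 35.1 | 45.6 |
| green | 2.00 | 35.7 | 41.0 |
| green | 3.00 | 35.2 | 36.9 |
| green | 4.00 | 34.4 | 35.3 |
| red | 0.500 | 12.9 | 82.8 |
| red | 0.667 | 17.1 | 78.3 |
| red | 1.00 | 21.4 | 71.2 |
| red | 1.33 | 24.2 | 67.2 |
| red | 2.00 | 25.0 | 61.7 |
| red | 3.00 | 24.7 | 58.4 |
| red | 4.00 | 23.9 | 56.3 |

(standard deviation of a reading: 0.5 percentage points)

* time, not beyond 10 h, at which the flask holds most target
* the amount of target, in percent of the starting material charged, at that time
* the first time at which target reaches 11%, in the same percent

- the earlier runs were read with a standard deviation of 0.5 percentage points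

Let A be the starting material and P the target, both as percentages of the charge. What has left A is a crude ceiling on P, 59.0% in the green run at 2.00 h. Take from it the gap G, the share of the charge that is neither A nor P, the mass-balance deficit:

G = whole charge − A − P = 23.3% at 2.00 h

P rises while A falls by more than G grows. Compare the two across each interval of the green run:

1.33 h to 2.00 h: A falls 4.6 points, G grows 4 points

2.00 h to 3.00 h: A falls 4.1 points, G grows 4.6 points

So the readings place the top between 1.33 h and 3.00 h. From below, P is bounded by the reading 35.7%. From above, the net gain is shrinking, so what follows 2.00 h adds less than the last net gain, which gives 36.3%. The lower bound carries the scatter of 0.5 points. The upper bound is 2 times the reading at 2.00 h less the reading at 1.33 h, because the readings of A cancel, so its scatter is 1.1 points.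

The forecast, inside this bracket, gives 35.8% at 2 h and the asked level at 0.31 h, noting that “the top is flat, so its time is poorly fixed”.

The flask gives 36.1% at 2.04 h, under the upper bound, and reaches the asked level at 0.292 h.

    intermediate ⇌ target + by-product (K = 0.0180 M, k = 0.0130 s⁻¹)
    starting material + intermediate → side product (k = 0.00610 L mol⁻¹ s⁻¹)
    starting material + reagent ⇌ intermediate (K = 36.0 L mol⁻¹, k = 0.0170 L mol⁻¹ s⁻¹)

At 2.04 h the flask's gap stands as 14.5% intermediate and 9.06% side product. The same flask read at 2.5 h holds 38.4% starting material, and G plus half of 4.6 points leaves 36.0% for target, where 35.9% stands. The largest single check on target is the back reaction of target + by-product to intermediate: the run without it reaches 95.2% of target, not 36.1%.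

The earlier runs and the new flask are calculated on assumed constants; scatter was added.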